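(The numbers are assumed; what happens was integrated by code.)

I judged this flask by one ratio: the rate at which electrophile goes to target over the rate at which it goes to homo dimer.

    nucleophile + acid set free ⇌ protonated nucleophile, settled at all times (K1 = 1.1 × 10⁵ /M)
    acid set free + free base ⇌ salt of the base (K2 = 3.3 × 10⁶ /M, k2 = 370 /M/s)
    2 electrophile → homo dimer (k3 = 16 /M/s)
    electrophile + nucleophile → acid set free + target (k4 = 1300 /M/s)
    solid nucleophile ⇌ nucleophile, rate k5*(cs5 - [nucleophile]) while solid is left; crystals form when [nucleophile] > cs5 (cs5 = 0.57 mM, k5 = 0.73 /s)

electrophile 10 mM; free base 3.00 equiv; solid nucleophile 0.800 equiv; time 2.0 min

- percent here means electrophile units held: one homo dimer counts as two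
- two of one species on the left: rate k times its square, two consumed each time
- solid nucleophile is a solid; its amount is given per volume of the solution
- at the start none of the solid nucleophile is in solution
- the reaction counts as stopped when no species that holds the electrophile changes by six tenths of a point or more over the second half of the time
- run time (flask): 2.0 min

- why nothing more happens at 2.0 min, or that something still does (for what has run out or reacted, a solid counts together with what of it has only dissolved) (the nucleophile has run out first / forward and back rates have come level / all of the electrophile has reacted / it is still moving / the free base has run out first)
- how much target there is at 2.0 min, in percent of the electrophile charged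

**Two drains.** No nucleophile was dissolved at the start, so I drew target leaving zero with a flat slope. Dissolved nucleophile is consumed as it dissolves, so, protonation apart, I let the slope build within about 0.0728 s, the reciprocal of the dissolution coefficient plus k4 times the electrophile charged. The electrophile then consumed dissolved nucleophile at 13.0 /s, faster than it dissolved. Dissolution was therefore the rate-limiting step, and target rose at a ceiling J, the dissolution coefficient times the solubility: 0.416 mM/s. Dimerisation started faster, at 3.20 mM/s.

**Equal shares.** I took a ratio of one as the zero of the scale. This gave the crossover level A×, the electrophile concentration at which J equals the loss to homo dimer: 3.61 mM. At level A the ratio is the square of A× over A, and target's share of the electrophile lost is that ratio over one plus itself. Dimerisation alone brought the electrophile down to A× in about 5.54 s, the knee of the curve.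

**The level.** As a rough reckoning I let the share switch at a ratio of one: electrophile above A× went to homo dimer, and electrophile below A× went to target. The curve then levelled at A× over the charge, 36.1 %. The knee plus that target made at J came to about 14.2 s, shorter than the run. That target needed less nucleophile than the 8.00 mM charged, so I expected the electrophile to end first.

**The forecast.** It said all of the electrophile has reacted and gave 40 %, within 36 % to 44 %, by “Weighing that capped rate against the dimer loss”. My figure stood 3.9 percentage points below it.

**The flask.** The simulation gave all of the electrophile has reacted, with 0 % of it left, and 39.2 % of target. The ratio read 0.018 just after the start, below my 0.130 for nucleophile at its ceiling, and 1.6 at 0.0998 min. Target moved by 5 points, a step that ends outside the forecast's range on either side, at the nearest electrophile charges 8.36 mM and 12.1 mM.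

**Scant solid.** In the neighbour flask with 0.320 equiv of solid nucleophile, A× stayed 3.61 mM, but the charge held 3.20 mM, and I took the lower, 32.0 %. That neighbour flask gave 32.0 %, with 0 % of its solid nucleophile left.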